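How much target stands in a stirred flask after 4.0 d, when its second reactant has to cross from a held gas phase?

starting material 0.30 M; gas phase 14 mM (held); time 4.0 d
    starting material + dissolved gas ⇌ target (K1 = 534 M⁻¹, k1 = 8.59 M⁻¹ h⁻¹)
    dissolved gas + target → over-reaction product (k2 = 1.67 M⁻¹ h⁻¹)
    gas phase ⇌ dissolved gas, rate k3*(csat - [dissolved gas]) (k3 = 0.288 h⁻¹, csat = 14 mM)
- amount of target at 4.0 d, in percent of the starting material charged
- concentration of dissolved gas in solution at 4.0 d, in percent of saturation

The end state, over-reaction product, costs two dissolved gas per starting material, which is 200 % of the charge. By forward binding alone, with the other concentrations as charged, dissolved gas has a half-life of 0.27 h, shorter than the 2.41 h in which the crossing closes half of the gap to saturation, so at the start the crossing is the rate-limiting step. The clock is therefore the delivery number 129 %, the most gas that can cross in the time into a solution kept empty, as a share of the starting material charged. It stands below the cost of the end state.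

My own reckoning makes two guesses. Starting material falls exponentially with the delivery number, leaving 27.5 %. Target stands near its top, so the crossing feeds two equal streams, net binding and over-reaction. Solved together, these balances give dissolved gas at 5.15 mM, or 36.8 % of saturation, and target at 49.3 %.

The forecast gives 51 % and 38 %, starting from “Gas transfer limits the reaction”. The simulation gives 51.7 % and 38.3 %.

This flask owes its reading to slow delivery together with the time of reading: without resistance to crossing it holds 14.7 % target at 4.0 d, and left until 40.0 d it holds 0 %. At 4.0 d this flask holds 26 % starting material.

In the neighbour flask read at 40 h, the delivery number is 53.8 %, so 58.4 % of the starting material should remain. That flask holds 59 %.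

(The numbers of this flask are assumed; the result is computed.)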